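**Retrosynthetic overview**
- Late stage: free the phenol from its acetate, make the C11 alcohol by Luche reduction of a C4 formyl group, and put the coumaroyl unit on the primary C10–OH of a triol by selective esterification.
- Key disconnection: cyclopentane and dihydropyran are formed together from an acyclic aldehyde and malondialdehyde by a domino Knoevenagel / intramolecular oxa-Diels–Alder reaction. The dienophile is an (E)-enol ester that already carries the (S)-3-methylpentanoyl group, so C1, C5 and C9 are set in that one operation.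
- The (E)-enol ester comes from a terminal alkyne (hydroboration, copper-catalysed acyloxylation); the aldehyde comes from a primary triethylsilyl ether.
- C8 comes from acetylide addition to a 4-substituted 1,3-dioxan-5-one; C7 comes from RAMP-hydrazone alkylation of 2,2-dimethyl-1,3-dioxan-5-one.
- Ring order: the bought 1,3-dioxane (kept as a temporary stereocontrol ring) → cyclopentane and dihydropyran simultaneously → dioxane opened.

Assumption: RAMP, (S)-3-methylpentanoic acid, sodium malondialdehyde and (E)-4-acetoxycinnamic acid are bought; atom labels follow iridoid numbering (C1 acetal, C3=C4 enol ether, C5/C9 ring fusion, C7 CHOH, C8 quaternary carbinol, C10 its CH2O, C11 the carbon on C4).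

**Step 1**
Reactants: 1 2,2-dimethyl-1,3-dioxan-5-one; 2 (R)-1-amino-2-(methoxymethyl)pyrrolidine (RAMP)
Product: 3 (R)-N-(2,2-dimethyl-1,3-dioxan-5-ylidene)-2-(methoxymethyl)pyrrolidin-1-amine
Conditions: benzene, reflux, Dean–Stark
Reagents that add atoms: none
Why: Hydrazone formation (attachment of the Enders auxiliary) is driven to completion by azeotropic removal of water and creates no new stereocentre.

**Step 2**
Reactants: 4 2-iodoethanol
Product: 5 (2-iodoethoxy)triethylsilane
Conditions: Et3SiCl, imidazole, CH2Cl2, 0 °C → rt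
Reagents that add atoms: chlorotriethylsilane, CC[Si](Cl)(CC)CC
Why: Imidazole-promoted silylation of a primary alcohol is routine and gives the electrophile with a primary triethylsilyl ether that later serves as a masked aldehyde.

**Step 3**
Reactants: 3 RAMP hydrazone; 5 (2-iodoethoxy)triethylsilane
Product: 8 (4R)-2,2-dimethyl-4-[2-(triethylsilyloxy)ethyl]-1,3-dioxan-5-one, via lithium azaenolate 6 (not isolated), via alkylated hydrazone 7 (not isolated)
Conditions: t-BuLi, THF, −78 °C; 5, −100 °C → rt; then O3, CH2Cl2, −78 °C, argon purge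
Reagents that add atoms: ozone, [O-][O+]=O
Why: In the Enders RAMP-hydrazone alkylation the chelated lithium azaenolate is alkylated on the face away from the methoxymethyl arm, which with RAMP gives the (R) centre (C7), and ozonolysis of the C=N bond then releases the ketone without racemisation while the auxiliary leaves as its nitrosamine.

**Step 4**
Reactants: 8 (4R)-ketone
Product: 10 (4R,5S)-5-ethynyl-2,2-dimethyl-5-(triethylsilyloxy)-4-[2-(triethylsilyloxy)ethyl]-1,3-dioxane, via bromomagnesium alkoxide 9 (not isolated)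
Conditions: HC≡CMgBr (1.2 equiv), THF, −78 → −20 °C; then Et3SiOTf, −78 → 0 °C
Reagents that add atoms: ethynylmagnesium bromide, C#C[Mg]Br; triethylsilyl trifluoromethanesulfonate, CC[Si](CC)(CC)OS(=O)(=O)C(F)(F)F
Why: Grignard 1,2-addition to a 1,3-dioxan-5-one occurs by axial attack (anti to the axial α-C–H bonds, no 1,3-diaxial hydrogens on that face), which puts the ethynyl group cis to the equatorial side chain and the oxygen trans to it (C8 as in the target), and the alkoxide is silylated in the same flask so that it cannot later add to the Knoevenagel acceptor.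

**Step 5**
Reactants: 10 alkyne
Product: 11 2-[(E)-2-{(4R,5S)-2,2-dimethyl-5-(triethylsilyloxy)-4-[2-(triethylsilyloxy)ethyl]-1,3-dioxan-5-yl}ethenyl]-4,4,5,5-tetramethyl-1,3,2-dioxaborolane
Conditions: pinacolborane, Cp2Zr(H)Cl (10 mol%), Et3N (10 mol%), neat, 60 °C
Reagents that add atoms: pinacolborane, [H]B1OC(C)(C)C(C)(C)O1
Why: Zirconium-catalysed hydroboration of a terminal alkyne is a syn, anti-Markovnikov addition that gives only the (E)-alkenyl boronate and tolerates silyl ethers and the acetonide.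

**Step 6**
Reactants: 11 (E)-alkenyl boronate; 12 (S)-3-methylpentanoic acid
Product: 13 (E)-2-{(4R,5S)-2,2-dimethyl-5-(triethylsilyloxy)-4-[2-(triethylsilyloxy)ethyl]-1,3-dioxan-5-yl}ethenyl (3S)-3-methylpentanoate
Conditions: 12 (2 equiv), CuBr (20 mol%), DMAP, 4 Å MS, O2 (1 atm), MeCN, 50 °C
Reagents that add atoms: none
Why: This Chan–Lam-type copper-catalysed aerobic C–O coupling of an alkenylboron compound with a carboxylic acid proceeds with retention of alkene geometry, so the (E)-enol ester is obtained with the acid's stereocentre untouched.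

**Step 7**
Reactants: 13 (E)-enol ester
Product: 14 (E)-2-[(4R,5S)-2,2-dimethyl-4-(2-oxoethyl)-5-(triethylsilyloxy)-1,3-dioxan-5-yl]ethenyl (3S)-3-methylpentanoate
Conditions: (COCl)2, DMSO, CH2Cl2, −78 → −30 °C; Et3N, → 0 °C
Reagents that add atoms: none
Why: Under Swern conditions the chlorosulfonium salt cleaves the unhindered primary Si–O bond and the resulting alkoxysulfonium ylide collapses to the aldehyde, whereas the tertiary silyl ether (hindered, no α-hydrogen), the acetonide and the enol ester are inert.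

**Step 8**
Reactants: 14 aldehyde; 15 sodium malondialdehyde (sodium 3-oxoprop-1-en-1-olate, NaOCH=CHCHO)
Product: 17 tricyclic (1R,5R,7R,8S,9R)-4-formyl-7-O,10-O-isopropylidene-8-O-triethylsilyl iridoid core bearing the C1 (3S)-3-methylpentanoate, via alkylidene malondialdehyde 16 (not isolated)
Conditions: 15 (1.5 equiv), AcOH (1.5 equiv), ethylenediammonium diacetate (10 mol%), 4 Å MS, MeCN, 0 → 60 °C
Reagents that add atoms: none
Why: Proposed new method: the closest known reaction is the Tietze domino Knoevenagel / intramolecular hetero-Diels–Alder reaction of alkylidene-1,3-dicarbonyls with tethered alkenes or enol ethers, here extended to an enol ester dienophile; it should work because alkylidene malondialdehyde 16 is a very electron-poor 1-oxadiene whose C5 is attacked by the nucleophilic β-carbon (C9) of the enol ester while a formyl oxygen closes onto C1 in an inverse-electron-demand [4+2] step, the three-atom tether enforcing cis ring fusion (H5/H9 cis), the E geometry being transferred suprafacially so that the C1 acyloxy group is cis to H9, and the diene adding on the convex face of the chair dioxane (axial vinyl, equatorial side chain), anti to the acetonide, which fixes C5 and C9 relative to C7 and C8.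

**Step 9**
Reactants: 17 tricyclic acetonide
Product: 18 (1R,4aR,6R,7S,7aR)-4-formyl-6,7-dihydroxy-7-(hydroxymethyl)-1,4a,5,6,7,7a-hexahydrocyclopenta[c]pyran-1-yl (3S)-3-methylpentanoate
Conditions: TFA/H2O (9:1), 0 °C
Reagents that add atoms: none
Why: Acid-catalysed acetal hydrolysis and protodesilylation free the three hydroxyls, while the acyloxy acetal and the enol ether survive because the ring oxygen is conjugated to the C4 formyl group (vinylogous ester) and cannot easily support an oxocarbenium ion.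

**Step 10**
Reactants: 18 triol; 19 (E)-4-acetoxycinnamic acid
Product: 20 (1R,4aR,6R,7S,7aR)-7-{[(E)-3-(4-acetoxyphenyl)prop-2-enoyl]oxymethyl}-4-formyl-6,7-dihydroxy-1,4a,5,6,7,7a-hexahydrocyclopenta[c]pyran-1-yl (3S)-3-methylpentanoate
Conditions: 19 (1.05 equiv), DIC, DMAP (10 mol%), CH2Cl2, −20 → 0 °C
Reagents that add atoms: none
Why: In this Steglich esterification the primary C10–OH reacts much faster than the hindered secondary C7–OH and the tertiary C8–OH, and the C11 carbon is still an aldehyde so no second primary alcohol competes.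

**Step 11**
Reactants: 20 aldehyde
Product: 21 (1R,4aR,6R,7S,7aR)-7-{[(E)-3-(4-acetoxyphenyl)prop-2-enoyl]oxymethyl}-6,7-dihydroxy-4-(hydroxymethyl)-1,4a,5,6,7,7a-hexahydrocyclopenta[c]pyran-1-yl (3S)-3-methylpentanoate
Conditions: NaBH4, CeCl3·7H2O, MeOH, −40 °C; pH 7 phosphate buffer
Reagents that add atoms: none
Why: Luche reduction gives clean 1,2-reduction of the β-alkoxy enal to the allylic alcohol at low temperature and leaves the cinnamate, the aryl acetate and the C1 ester untouched.

**Step 12**
Reactants: 21 aryl acetate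
Product: 22 (1R,4aR,6R,7S,7aR)-6,7-dihydroxy-4-(hydroxymethyl)-7-{[(E)-3-(4-hydroxyphenyl)prop-2-enoyl]oxymethyl}-1,4a,5,6,7,7a-hexahydrocyclopenta[c]pyran-1-yl (3S)-3-methylpentanoate (target)
Conditions: NH4OAc, MeOH/H2O (4:1), rt
Reagents that add atoms: none
Why: Neutral solvolysis with ammonium acetate removes the unhindered aryl acetate (phenoxide is the best leaving group present) faster than it touches the hindered β-branched C1 ester or the conjugated cinnamate.

**Compound list**
1 | 2,2-dimethyl-1,3-dioxan-5-one | CC1(C)OCC(=O)CO1 | starting material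
2 | (R)-1-amino-2-(methoxymethyl)pyrrolidine (RAMP) | COC[C@H]1CCCN1N | starting material
3 | (R)-N-(2,2-dimethyl-1,3-dioxan-5-ylidene)-2-(methoxymethyl)pyrrolidin-1-amine | COC[C@H]1CCCN1N=C1COC(C)(C)OC1 | intermediate
4 | 2-iodoethanol | OCCI | starting material
5 | (2-iodoethoxy)triethylsilane | CC[Si](CC)(CC)OCCI | intermediate
6 | lithium azaenolate of 3 | [Li+].COC[C@H]1CCCN1[N-]C1=COC(C)(C)OC1 | intermediate
7 | (R)-N-{(4R)-2,2-dimethyl-4-[2-(triethylsilyloxy)ethyl]-1,3-dioxan-5-ylidene}-2-(methoxymethyl)pyrrolidin-1-amine | COC[C@H]1CCCN1N=C1COC(C)(C)O[C@@H]1CCO[Si](CC)(CC)CC | intermediate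
8 | (4R)-2,2-dimethyl-4-[2-(triethylsilyloxy)ethyl]-1,3-dioxan-5-one | O=C1COC(C)(C)O[C@@H]1CCO[Si](CC)(CC)CC | intermediate
9 | bromomagnesium (4R,5S)-5-ethynyl-2,2-dimethyl-4-[2-(triethylsilyloxy)ethyl]-1,3-dioxan-5-olate | CC[Si](CC)(CC)OCC[C@H]1OC(C)(C)OC[C@@]1(O[Mg]Br)C#C | intermediate
10 | (4R,5S)-5-ethynyl-2,2-dimethyl-5-(triethylsilyloxy)-4-[2-(triethylsilyloxy)ethyl]-1,3-dioxane | CC[Si](CC)(CC)OCC[C@H]1OC(C)(C)OC[C@@]1(O[Si](CC)(CC)CC)C#C | intermediate
11 | 2-[(E)-2-{(4R,5S)-2,2-dimethyl-5-(triethylsilyloxy)-4-[2-(triethylsilyloxy)ethyl]-1,3-dioxan-5-yl}ethenyl]-4,4,5,5-tetramethyl-1,3,2-dioxaborolane | CC[Si](CC)(CC)OCC[C@H]1OC(C)(C)OC[C@@]1(O[Si](CC)(CC)CC)/C=C/B1OC(C)(C)C(C)(C)O1 | intermediate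
12 | (S)-3-methylpentanoic acid | CC[C@H](C)CC(=O)O | starting material
13 | (E)-2-{(4R,5S)-2,2-dimethyl-5-(triethylsilyloxy)-4-[2-(triethylsilyloxy)ethyl]-1,3-dioxan-5-yl}ethenyl (3S)-3-methylpentanoate | CC[Si](CC)(CC)OCC[C@H]1OC(C)(C)OC[C@@]1(O[Si](CC)(CC)CC)/C=C/OC(=O)C[C@@H](C)CC | intermediate
14 | (E)-2-[(4R,5S)-2,2-dimethyl-4-(2-oxoethyl)-5-(triethylsilyloxy)-1,3-dioxan-5-yl]ethenyl (3S)-3-methylpentanoate | O=CC[C@H]1OC(C)(C)OC[C@@]1(O[Si](CC)(CC)CC)/C=C/OC(=O)C[C@@H](C)CC | intermediate
15 | sodium malondialdehyde (sodium 3-oxoprop-1-en-1-olate) | [Na+].[O-]/C=C/C=O | starting material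
16 | (E)-2-[(4R,5S)-4-(3-formyl-4-oxobut-2-en-1-yl)-2,2-dimethyl-5-(triethylsilyloxy)-1,3-dioxan-5-yl]ethenyl (3S)-3-methylpentanoate | O=CC(C=O)=CC[C@H]1OC(C)(C)OC[C@@]1(O[Si](CC)(CC)CC)/C=C/OC(=O)C[C@@H](C)CC | intermediate
17 | tricyclic (1R,5R,7R,8S,9R)-4-formyl-7-O,10-O-isopropylidene-8-O-triethylsilyl iridoid core, C1 (3S)-3-methylpentanoate | CC[C@H](C)CC(=O)O[C@H]1OC=C(C=O)[C@@H]2C[C@H]3OC(C)(C)OC[C@@]3(O[Si](CC)(CC)CC)[C@H]12 | intermediate
18 | (1R,4aR,6R,7S,7aR)-4-formyl-6,7-dihydroxy-7-(hydroxymethyl)-1,4a,5,6,7,7a-hexahydrocyclopenta[c]pyran-1-yl (3S)-3-methylpentanoate | CC[C@H](C)CC(=O)O[C@H]1OC=C(C=O)[C@@H]2C[C@@H](O)[C@@](O)(CO)[C@H]12 | intermediate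
19 | (E)-4-acetoxycinnamic acid | CC(=O)Oc1ccc(/C=C/C(=O)O)cc1 | starting material
20 | C10 4-acetoxycinnamate of 18 | CC[C@H](C)CC(=O)O[C@H]1OC=C(C=O)[C@@H]2C[C@@H](O)[C@@](O)(COC(=O)/C=C/c3ccc(OC(C)=O)cc3)[C@H]12 | intermediate
21 | C11 alcohol, phenol still acetylated | CC[C@H](C)CC(=O)O[C@H]1OC=C(CO)[C@@H]2C[C@@H](O)[C@@](O)(COC(=O)/C=C/c3ccc(OC(C)=O)cc3)[C@H]12 | intermediate
22 | CNP0241834.3 | CC[C@H](C)CC(=O)O[C@H]1OC=C(CO)[C@@H]2C[C@@H](O)[C@@](O)(COC(=O)/C=C/c3ccc(O)cc3)[C@H]12 | target

**Step count**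
Total steps: 12. Longest linear sequence: 11 (steps 1 and 3–12 from 1, or steps 2–12 from 4).

**Steps most likely to fail, each with a fallback**

Step 8 (key domino reaction). The enol ester may be too poor a dienophile, so that 16 oligomerises or adds a second malondialdehyde. The fallback sets out from boronate 11 and swaps the dienophile class. A copper-promoted etherification of 11 with 4-methoxybenzyl alcohol (Cu(OAc)2, Et3N, neat alcohol, rt) gives the (E)-enol 4-methoxybenzyl ether F1. Direct Swern oxidation of F1 gives the aldehyde F2. The classical Tietze reaction of F2 with 15, now with an electron-rich enol ether dienophile, gives the C1 O-(4-methoxybenzyl) acetal F3. DDQ in buffered CH2Cl2 unmasks the lactol F4, and Steglich acylation of F4 with 12 (DIC, DMAP) on the convex face comes back to the route at 17.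

Step 6 (acyloxylation of the pinacol boronate). Transmetalation of the hindered pinacol ester to copper may be slow. The fallback sets out from alkyne 10: hydrozirconation with Cp2Zr(H)Cl (THF, rt) and iodinolysis (I2, 0 °C) give the (E)-vinyl iodide F5. An Ullmann-type copper-catalysed vinylation of the carboxylate of 12 (CuI, N,N'-dimethylethylenediamine, Cs2CO3, toluene, 80 °C) proceeds with retention of geometry and comes back to the route at 13.

Step 12 (aryl acetate removal beside the acyloxy acetal). The C1 ester is an activated, anomeric-type ester and may be partly cleaved. The fallback sets out from triol 18 and changes the phenol protecting group to one removed by fluoride. p-Coumaric acid is silylated (t-BuMe2SiCl, imidazole, DMF; then K2CO3, aqueous MeOH to free the acid) to give (E)-4-(tert-butyldimethylsilyloxy)cinnamic acid F6. Steglich esterification of 18 with F6 gives the silyl-protected C10 ester F7, and Luche reduction gives the silyl-protected C11 alcohol F8. Buffered fluoride (Bu4NF/AcOH, THF, 0 °C) then comes back to the route at the target 22.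

**Further compounds**
F1 | step 8 | (E)-enol 4-methoxybenzyl ether from 11 | CC[Si](CC)(CC)OCC[C@H]1OC(C)(C)OC[C@@]1(O[Si](CC)(CC)CC)/C=C/OCc1ccc(OC)cc1
F2 | step 8 | aldehyde from F1 | O=CC[C@H]1OC(C)(C)OC[C@@]1(O[Si](CC)(CC)CC)/C=C/OCc1ccc(OC)cc1
F3 | step 8 | tricyclic C1 O-(4-methoxybenzyl) acetal | COc1ccc(CO[C@H]2OC=C(C=O)[C@@H]3C[C@H]4OC(C)(C)OC[C@@]4(O[Si](CC)(CC)CC)[C@H]23)cc1
F4 | step 8 | tricyclic C1 lactol | O[C@H]1OC=C(C=O)[C@@H]2C[C@H]3OC(C)(C)OC[C@@]3(O[Si](CC)(CC)CC)[C@H]12
F5 | step 6 | (E)-vinyl iodide from 10 | CC[Si](CC)(CC)OCC[C@H]1OC(C)(C)OC[C@@]1(O[Si](CC)(CC)CC)/C=C/I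
F6 | step 12 | (E)-4-(tert-butyldimethylsilyloxy)cinnamic acid | CC(C)(C)[Si](C)(C)Oc1ccc(/C=C/C(=O)O)cc1
F7 | step 12 | silyl-protected C10 ester of 18 | CC[C@H](C)CC(=O)O[C@H]1OC=C(C=O)[C@@H]2C[C@@H](O)[C@@](O)(COC(=O)/C=C/c3ccc(O[Si](C)(C)C(C)(C)C)cc3)[C@H]12
F8 | step 12 | silyl-protected C11 alcohol | CC[C@H](C)CC(=O)O[C@H]1OC=C(CO)[C@@H]2C[C@@H](O)[C@@](O)(COC(=O)/C=C/c3ccc(O[Si](C)(C)C(C)(C)C)cc3)[C@H]12
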